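The cyclopentane is cut between its ring CH2 and its C(OH)CH3 carbon: it is grown from a cyclobutane. Dichloroketene and a chiral vinyl ether give a cyclobutanone whose carbonyl carbon receives an acetyl group; a Lewis-acid α-ketol rearrangement of this 1-acetylcyclobutanol then shifts the ring CH2 onto the acetyl carbon. This one operation makes the five-membered ring, sets the tertiary methyl carbinol cis to the ether oxygen that becomes the lactone oxygen, and leaves a ketone at the carbon that will carry the cyclohexene; the CCl2 group blocks the alternative shift. Later an amine-mediated Michael/Mannich annulation fuses γ-lactone and cyclohexenone, and a spiro-butenolide is β-hydroxylated last.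

Key step: step 7

Remark (assumption): the (R)-configured auxiliary alcohol is assumed to give the (3R)-cyclobutanone (ketene anti to the aryl group of the s-trans vinyl ether); if the sense were opposite, the (S)-alcohol would be used.
Remark (notation): R* = (1R)-1-(2,4,6-triisopropylphenyl)ethyl; the starting materials are taken as commercial.

Step 1
Reactants: 1 (S)-(+)-carvone
Product: 2 trans-carvone oxide (epoxide oxygen anti to the isopropenyl group)
Conditions: 30 % H2O2, NaOH (cat.), MeOH, 0 °C
Reagents that add atoms: hydrogen peroxide, OO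
Why: Weitz–Scheffer nucleophilic epoxidation should attack only the electron-poor enone C=C, anti to the isopropenyl group; the two epoxide centres are destroyed again in step 2.

Step 2
Reactants: 2 trans-carvone oxide
Product: 3 (3S)-5-oxo-3-(prop-1-en-2-yl)pentanoic acid
Conditions: H5IO6, THF/H2O, 0 °C to rt
Reagents that add atoms: water, O; periodic acid, O=I(O)(O)(O)(O)O
Why: Periodic acid should hydrolyse the epoxide and carry out two Malaprade-type cleavages (1,2-diol, then α-dicarbonyl), excising the methyl-bearing carbon as acetic acid and leaving acid and aldehyde arms differentiated at the untouched isopropenyl stereocentre.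

Step 3
Reactants: 3 (3S)-5-oxo-3-(prop-1-en-2-yl)pentanoic acid
Product: 4 methyl (3S)-5-oxo-3-(prop-1-en-2-yl)pentanoate
Conditions: MeI, KHCO3, DMF, rt
Reagents that add atoms: iodomethane, CI
Why: SN2 O-methylation of the carboxylate under weakly basic conditions should leave the enolisable aldehyde and the stereocentre untouched.

Step 4
Reactants: 5 (1R)-1-(2,4,6-triisopropylphenyl)ethanol
Product: 6 (1R)-1-(2,4,6-triisopropylphenyl)ethyl vinyl ether
Conditions: vinyl acetate, [Ir(cod)Cl]2 (cat.), Na2CO3, toluene, 100 °C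
Reagents that add atoms: vinyl acetate, C=COC(C)=O
Why: Iridium-catalysed transfer vinylation should move the vinyl group to the alcohol oxygen without touching the benzylic stereocentre.

Step 5
Reactants: 6 (1R)-1-(2,4,6-triisopropylphenyl)ethyl vinyl ether; 7 trichloroacetyl chloride
Product: 9 (3R)-2,2-dichloro-3-(R*O)cyclobutan-1-one, via dichloroketene 8 (not isolated)
Conditions: Zn–Cu, Et2O, 0 °C to rt, slow addition of 7
Reagents that add atoms: none
Why: Ketene–enol ether [2+2] cycloaddition should bond the ketene carbonyl carbon to the nucleophilic CH2 terminus, with the ketene approaching the s-trans vinyl ether anti to the aryl group of the auxiliary, which sets the alkoxy-bearing ring carbon.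

Step 6
Reactants: 9 (3R)-2,2-dichloro-3-(R*O)cyclobutan-1-one; 10 ethyl vinyl ether
Product: 13 1-[(1R,3R)-2,2-dichloro-1-hydroxy-3-(R*O)cyclobutyl]ethan-1-one, via 1-ethoxyvinyllithium 11 (not isolated), via enol ether adduct 12 (not isolated)
Conditions: 10, t-BuLi, THF, −78 to 0 °C; CeCl3, −78 °C; then 9; 1 M HCl, THF, 0 °C
Reagents that add atoms: water, O
Why: Organocerium 1,2-addition of the acyl-anion equivalent should occur anti to the 3-alkoxy group (carbinol OH cis to the ether oxygen), and mild hydrolysis of the enol ether unveils the methyl ketone.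

Step 7
Reactants: 13 1-[(1R,3R)-2,2-dichloro-1-hydroxy-3-(R*O)cyclobutyl]ethan-1-one
Product: 14 (3R,5S)-2,2-dichloro-5-hydroxy-5-methyl-3-(R*O)cyclopentan-1-one
Conditions: Sc(OTf)3 (10 mol %), CH2Cl2, −20 °C to rt
Reagents that add atoms: none
Why: Scandium(III) should chelate the tertiary hydroxyl and the acetyl oxygen in a syn-periplanar array, and the ring CH2 then undergoes a suprafacial 1,2-shift from the carbinol carbon to the acetyl carbon while the carbinol carbon becomes the ring ketone. The closest known reaction type is the α-ketol (acyloin) rearrangement in its strain-driven, ring-expanding form known for 1-acylcyclobutanols. No ring is closed by cyclisation: the cyclopentane arises by one-carbon ring expansion of the cyclobutane through this 1,2-alkyl shift. The new stereocentre, the tertiary methyl carbinol, is controlled by the chelate geometry together with the cis relation of hydroxyl and ether oxygen fixed in step 6, which should place the new hydroxyl cis to the ether oxygen. The step needs migration of CH2 and not of CCl2, which the poor migratory aptitude of the dichlorinated carbon secures, and relief of four-ring strain should make it irreversible.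

Step 8
Reactants: 14 (3R,5S)-2,2-dichloro-5-hydroxy-5-methyl-3-(R*O)cyclopentan-1-one
Product: 15 (2S,4R)-2-hydroxy-2-methyl-4-(R*O)cyclopentan-1-one
Conditions: Bu3SnH, AIBN (cat.), toluene, 80 °C
Reagents that add atoms: none
Why: Tin-hydride radical hydrodechlorination should remove both α-chlorines through the α-keto radical, which, unlike a zinc enolate, does not expel the β-alkoxy group.

Step 9
Reactants: 15 (2S,4R)-2-hydroxy-2-methyl-4-(R*O)cyclopentan-1-one
Product: 16 (2S,4R)-2,4-dihydroxy-2-methylcyclopentan-1-one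
Conditions: CF3CO2H, CH2Cl2, 0 °C; NaHCO3 (aq)
Reagents that add atoms: none
Why: SN1 acidolysis of the electron-rich benzylic ether should cleave the O–C bond on the auxiliary side, so the ring carbinol keeps its configuration.

Step 10
Reactants: 16 (2S,4R)-2,4-dihydroxy-2-methylcyclopentan-1-one
Product: 18 (1R,4S)-3-iodo-4-methylcyclopent-2-ene-1,4-diol, via hydrazone 17 (not isolated)
Conditions: N2H4·H2O, Et3N, EtOH, 70 °C; evaporate; I2, tetramethylguanidine, THF, 0 °C
Reagents that add atoms: iodine, II
Why: Barton vinyl iodide synthesis: iodine oxidation of the hydrazone gives an α-iodo cation that can lose only the CH2 proton, which should place the alkene toward the CH2 and the iodine on the carbon next to the tertiary carbinol.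

Step 11
Reactants: 18 (1R,4S)-3-iodo-4-methylcyclopent-2-ene-1,4-diol; 19 3,3-dimethoxypropanoic acid
Product: 20 (1R,4S)-4-hydroxy-3-iodo-4-methylcyclopent-2-en-1-yl 3,3-dimethoxypropanoate
Conditions: DCC, DMAP (cat.), CH2Cl2, 0 °C
Reagents that add atoms: none
Why: Steglich esterification should acylate the secondary allylic hydroxyl and leave the hindered tertiary hydroxyl free.

Step 12
Reactants: 20 (1R,4S)-4-hydroxy-3-iodo-4-methylcyclopent-2-en-1-yl 3,3-dimethoxypropanoate; 4 methyl (3S)-5-oxo-3-(prop-1-en-2-yl)pentanoate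
Product: 21 (1R,4S)-4-hydroxy-3-[(3S)-1-hydroxy-5-methoxy-5-oxo-3-(prop-1-en-2-yl)pentyl]-4-methylcyclopent-2-en-1-yl 3,3-dimethoxypropanoate (both carbinol epimers)
Conditions: CrCl2, NiCl2 (cat.), DMSO, rt
Reagents that add atoms: none
Why: Nozaki–Hiyama–Kishi coupling: the alkenylchromium(III) species should add only to the aldehyde in the presence of esters, acetal and free tertiary hydroxyl; the new carbinol forms as an epimer mixture that is erased in step 13.

Step 13
Reactants: 21 allylic alcohol (both carbinol epimers)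
Product: 22 (1R,4S)-4-hydroxy-3-[(3S)-5-methoxy-5-oxo-3-(prop-1-en-2-yl)pentanoyl]-4-methylcyclopent-2-en-1-yl 3,3-dimethoxypropanoate
Conditions: Dess–Martin periodinane, NaHCO3, CH2Cl2, 0 °C to rt
Reagents that add atoms: none
Why: Dess–Martin oxidation should convert the secondary allylic alcohol into the cyclopentenyl ketone; the tertiary alcohol cannot be oxidised.

Step 14
Reactants: 22 enone acetal ester
Product: 25 tricyclic enone lactone (target skeleton with C=O in place of the spiro carbon; the three ring-fusion hydrogens cis, tertiary OH cis to the lactone oxygen), via enamino ester 23 (not isolated), via aminomethylene lactone 24 (not isolated)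
Conditions: pyrrolidine, CF3CO2H (1.2 equiv each), MeCN/H2O, 50 °C
Reagents that add atoms: none
Why: Acetal aminolysis should give a vinylogous carbamate whose α-carbon adds to the enone β-carbon from the face of the ester oxygen (5-exo-trig Michael addition, hence cis-fused lactone), and a six-membered Mannich-type closure onto the ketone α-CH2 with loss of pyrrolidine completes a Robinson-type annulation, the two epimerisable centres next to the carbonyls settling in the all-cis-fused tricycle.

Step 15
Reactants: 25 tricyclic enone lactone; 26 ethyl propiolate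
Product: 28 tertiary propargylic alcohol (ethyl ynoate on the former ketone carbon, OH on the face of the cyclopentane), via lithium acetylide 27 (not isolated)
Conditions: 26, LiHMDS, THF, −78 °C; CeCl3; then 25, −78 °C; NH4Cl (aq)
Reagents that add atoms: none
Why: 1,2-Addition of the cerium acetylide to the enone carbonyl should occur from the convex face, anti to the cyclopentane carbon on the neighbouring ring-fusion centre, which sets the tertiary carbinol.

Step 16
Reactants: 28 tertiary propargylic alcohol
Product: 30 spiro-butenolide, via Z-enoate 29 (not isolated)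
Conditions: H2 (1 atm), Lindlar catalyst, quinoline, EtOAc, rt; then PPTS (cat.), 40 °C
Reagents that add atoms: none
Why: Lindlar semihydrogenation should stop at the (Z)-enoate, whose ester lies next to the tertiary hydroxyl and lactonises to the spiro-butenolide without touching the other alkenes.

Step 17
Reactants: 30 spiro-butenolide
Product: 32 target CNP0148106.2, via boronate 31 (not isolated)
Conditions: B2pin2, CuCl (cat.), Josiphos-type ligand (matched enantiomer, cat.), NaOtBu (cat.), MeOH, THF, rt; then H2O2, pH 7 buffer, 0 °C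
Reagents that add atoms: hydrogen peroxide, OO; bis(pinacolato)diboron, B1(OC(C)(C)C(C)(C)O1)B1OC(C)(C)C(C)(C)O1 (boron of 31 only)
Why: Copper(I)–boryl conjugate addition should place boron on the butenolide β-carbon, the only Michael acceptor left, on the face chosen by the chiral ligand, and stereoretentive oxidation of the C–B bond gives the β-hydroxy lactone.

Compound list
1 | (S)-(+)-carvone | CC(=C)[C@H]1CC=C(C)C(=O)C1 | starting material
2 | trans-carvone oxide from (S)-carvone, epoxide oxygen anti to isopropenyl | CC(=C)[C@H]1C[C@@H]2O[C@]2(C)C(=O)C1 | intermediate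
3 | (3S)-5-oxo-3-(prop-1-en-2-yl)pentanoic acid | CC(=C)[C@H](CC(=O)O)CC=O | intermediate
4 | methyl (3S)-5-oxo-3-(prop-1-en-2-yl)pentanoate | CC(=C)[C@H](CC(=O)OC)CC=O | intermediate
5 | (1R)-1-(2,4,6-triisopropylphenyl)ethanol | C[C@@H](O)c1c(C(C)C)cc(C(C)C)cc1C(C)C | starting material
6 | (1R)-1-(2,4,6-triisopropylphenyl)ethyl vinyl ether | C[C@@H](OC=C)c1c(C(C)C)cc(C(C)C)cc1C(C)C | intermediate
7 | trichloroacetyl chloride | ClC(=O)C(Cl)(Cl)Cl | starting material
8 | dichloroketene | ClC(Cl)=C=O | intermediate
9 | (3R)-2,2-dichloro-3-(R*O)cyclobutan-1-one | C[C@@H](O[C@@H]1CC(=O)C1(Cl)Cl)c1c(C(C)C)cc(C(C)C)cc1C(C)C | intermediate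
10 | ethyl vinyl ether | C=COCC | starting material
11 | 1-ethoxyvinyllithium | [Li]C(=C)OCC | intermediate
12 | (1R,3R)-2,2-dichloro-1-(1-ethoxyvinyl)-3-(R*O)cyclobutan-1-ol, OH cis to the ether oxygen | C[C@@H](O[C@@H]1C[C@@](O)(C(=C)OCC)C1(Cl)Cl)c1c(C(C)C)cc(C(C)C)cc1C(C)C | intermediate
13 | 1-[(1R,3R)-2,2-dichloro-1-hydroxy-3-(R*O)cyclobutyl]ethan-1-one, OH cis to the ether oxygen | C[C@@H](O[C@@H]1C[C@@](O)(C(C)=O)C1(Cl)Cl)c1c(C(C)C)cc(C(C)C)cc1C(C)C | intermediate
14 | (3R,5S)-2,2-dichloro-5-hydroxy-5-methyl-3-(R*O)cyclopentan-1-one, OH cis to the ether oxygen | C[C@@H](O[C@@H]1C[C@](C)(O)C(=O)C1(Cl)Cl)c1c(C(C)C)cc(C(C)C)cc1C(C)C | intermediate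
15 | (2S,4R)-2-hydroxy-2-methyl-4-(R*O)cyclopentan-1-one | C[C@@H](O[C@@H]1C[C@](C)(O)C(=O)C1)c1c(C(C)C)cc(C(C)C)cc1C(C)C | intermediate
16 | (2S,4R)-2,4-dihydroxy-2-methylcyclopentan-1-one (cis-diol) | O[C@@H]1C[C@](C)(O)C(=O)C1 | intermediate
17 | hydrazone of 16 | O[C@@H]1C[C@](C)(O)C(=NN)C1 | intermediate
18 | (1R,4S)-3-iodo-4-methylcyclopent-2-ene-1,4-diol (cis-diol) | O[C@@H]1C[C@](C)(O)C(I)=C1 | intermediate
19 | 3,3-dimethoxypropanoic acid | COC(OC)CC(=O)O | starting material
20 | (1R,4S)-4-hydroxy-3-iodo-4-methylcyclopent-2-en-1-yl 3,3-dimethoxypropanoate | COC(OC)CC(=O)O[C@@H]1C[C@](C)(O)C(I)=C1 | intermediate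
21 | (1R,4S)-4-hydroxy-3-[(3S)-1-hydroxy-5-methoxy-5-oxo-3-(prop-1-en-2-yl)pentyl]-4-methylcyclopent-2-en-1-yl 3,3-dimethoxypropanoate, carbinol epimers | COC(OC)CC(=O)O[C@@H]1C[C@](C)(O)C(C(O)C[C@@H](CC(=O)OC)C(C)=C)=C1 | intermediate
22 | (1R,4S)-4-hydroxy-3-[(3S)-5-methoxy-5-oxo-3-(prop-1-en-2-yl)pentanoyl]-4-methylcyclopent-2-en-1-yl 3,3-dimethoxypropanoate | COC(OC)CC(=O)O[C@@H]1C[C@](C)(O)C(C(=O)C[C@@H](CC(=O)OC)C(C)=C)=C1 | intermediate
23 | (E)-3-(pyrrolidin-1-yl)acrylate ester corresponding to 22 | O=C(/C=C/N1CCCC1)O[C@@H]2C[C@](C)(O)C(C(=O)C[C@@H](CC(=O)OC)C(C)=C)=C2 | intermediate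
24 | cis-fused cyclopenta-γ-lactone with α-(pyrrolidin-1-ylmethylene) group and the keto side chain on the neighbouring ring carbon (that centre epimerisable) | O=C1O[C@@H]2C[C@](C)(O)C(C(=O)C[C@@H](CC(=O)OC)C(C)=C)[C@@H]2C1=CN3CCCC3 | intermediate
25 | tricyclic enone lactone: target skeleton with C=O in place of the spiro carbon | C=C(C)[C@H](CC(=O)OC)C1=C[C@@H]2C(=O)O[C@@H]3C[C@](C)(O)[C@@H]([C@H]23)C1=O | intermediate
26 | ethyl propiolate | C#CC(=O)OCC | starting material
27 | lithium acetylide of ethyl propiolate | [Li]C#CC(=O)OCC | intermediate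
28 | tertiary propargylic alcohol from 25, ethyl 3-substituted propiolate, OH on the face of the cyclopentane | C=C(C)[C@H](CC(=O)OC)C1=C[C@@H]2C(=O)O[C@@H]3C[C@](C)(O)[C@@H]([C@H]23)[C@@]1(O)C#CC(=O)OCC | intermediate
29 | (Z)-γ-hydroxy enoate from 28 | C=C(C)[C@H](CC(=O)OC)C1=C[C@@H]2C(=O)O[C@@H]3C[C@](C)(O)[C@@H]([C@H]23)[C@@]1(O)/C=C\C(=O)OCC | intermediate
30 | spiro-butenolide (target without the β-hydroxyl, C=C in the spiro-lactone) | C=C(C)[C@H](CC(=O)OC)C1=C[C@@H]2C(=O)O[C@@H]3C[C@](C)(O)[C@@H]([C@H]23)[C@]12OC(=O)C=C2 | intermediate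
31 | β-(pinacolboryl) spiro-lactone, boron where the hydroxyl of 32 stands | C=C(C)[C@H](CC(=O)OC)C1=C[C@@H]2C(=O)O[C@@H]3C[C@](C)(O)[C@@H]([C@H]23)[C@]12OC(=O)C[C@@H]2B4OC(C)(C)C(C)(C)O4 | intermediate
32 | CNP0148106.2 | C=C(C)[C@H](CC(=O)OC)C1=C[C@@H]2C(=O)O[C@@H]3C[C@](C)(O)[C@@H]([C@H]23)[C@]12OC(=O)C[C@@H]2O | target

Total step count: 17. Longest linear sequence: 14 steps (steps 4 to 17, from alcohol 5); the side chain 4 takes 3 steps.

Steps most likely to fail

Step 7. The process at risk is the stereochemical course of the shift: a non-chelated, anti-periplanar transition state would give the trans-diol, and the Lewis acid could ionise the acid-labile benzylic ether. The fallback sets out from cyclobutanone 9 and comes back at ketol 14; it also bypasses step 6. One-carbon homologation of 9 with diazomethane, in which only the non-chlorinated CH2 migrates, should give (3R)-2,2-dichloro-3-(R*O)cyclopentan-1-one F1. Its only enolisable position is silylated (TESOTf, Et3N) and oxidised with dimethyldioxirane (Rubottom oxidation) to the α-triethylsilyloxy ketone F2. Methylation of its enolate (LiHMDS, MeI) anti to the 3-alkoxy group should give the methylated silyl ether F3, and HF·pyridine then liberates 14.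

Step 14. The process at risk is loss of the tertiary β-hydroxyl (dehydration or retro-aldol cleavage) under amine catalysis, or a stalled Mannich closure after the Michael step. The fallback sets out from iodo diol 18 and comes back at enone 25 through an intramolecular Diels–Alder reaction. Esterification of 18 with propiolic acid (DCC) gives the propiolate F4; Nozaki–Hiyama–Kishi coupling with 4 gives the allylic alcohol F5 and Dess–Martin oxidation the ynoate enone F6. TBSOTf/Et3N converts the enone into its 2-silyloxy diene (the tertiary hydroxyl is silylated as well), which on warming should add to the tethered ynoate to give the bis-silylated cyclohexadiene lactone F7. Aqueous HF removes both silyl groups and DBU moves the lactone-conjugated double bond into conjugation with the ketone to give 25.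

Step 17. The process at risk is poor facial selectivity of the boryl addition at the spiro-butenolide, where ligand and spiro centre may be mismatched. The fallback sets out from butenolide 30 and comes back at 32 by inversion. Borylation and oxidation under substrate control (achiral ligand) would give the epimeric β-hydroxy lactone F8; Mitsunobu reaction with 4-nitrobenzoic acid (PPh3, DIAD) inverts the carbinol to the 4-nitrobenzoate F9, and K2CO3 in MeOH at 0 °C cleaves the ester to 32.

Further compounds
F1 | step 7 | (3R)-2,2-dichloro-3-(R*O)cyclopentan-1-one | C[C@@H](O[C@@H]1CCC(=O)C1(Cl)Cl)c1c(C(C)C)cc(C(C)C)cc1C(C)C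
F2 | step 7 | (3R)-2,2-dichloro-3-(R*O)-5-(triethylsilyloxy)cyclopentan-1-one, epimers at the silyloxy carbon | C[C@@H](O[C@@H]1CC(O[Si](CC)(CC)CC)C(=O)C1(Cl)Cl)c1c(C(C)C)cc(C(C)C)cc1C(C)C
F3 | step 7 | (3R,5S)-2,2-dichloro-5-methyl-3-(R*O)-5-(triethylsilyloxy)cyclopentan-1-one | C[C@@H](O[C@@H]1C[C@](C)(O[Si](CC)(CC)CC)C(=O)C1(Cl)Cl)c1c(C(C)C)cc(C(C)C)cc1C(C)C
F4 | step 14 | (1R,4S)-4-hydroxy-3-iodo-4-methylcyclopent-2-en-1-yl propiolate | C#CC(=O)O[C@@H]1C[C@](C)(O)C(I)=C1
F5 | step 14 | (1R,4S)-4-hydroxy-3-[(3S)-1-hydroxy-5-methoxy-5-oxo-3-(prop-1-en-2-yl)pentyl]-4-methylcyclopent-2-en-1-yl propiolate, carbinol epimers | C#CC(=O)O[C@@H]1C[C@](C)(O)C(C(O)C[C@@H](CC(=O)OC)C(C)=C)=C1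
F6 | step 14 | (1R,4S)-4-hydroxy-3-[(3S)-5-methoxy-5-oxo-3-(prop-1-en-2-yl)pentanoyl]-4-methylcyclopent-2-en-1-yl propiolate | C#CC(=O)O[C@@H]1C[C@](C)(O)C(C(=O)C[C@@H](CC(=O)OC)C(C)=C)=C1
F7 | step 14 | Diels–Alder adduct: cyclohexa-1,4-diene fused to lactone and cyclopentane, silyl enol ether and tertiary silyl ether (TBS) | C=C(C)[C@H](CC(=O)OC)C1C=C2C(=O)O[C@@H]3C[C@](C)(O[Si](C)(C)C(C)(C)C)C([C@H]23)=C1O[Si](C)(C)C(C)(C)C
F8 | step 17 | epimer of 32 at the hydroxyl-bearing carbon of the spiro-lactone | C=C(C)[C@H](CC(=O)OC)C1=C[C@@H]2C(=O)O[C@@H]3C[C@](C)(O)[C@@H]([C@H]23)[C@]12OC(=O)C[C@H]2O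
F9 | step 17 | 4-nitrobenzoate of 32 (inverted carbinol) | C=C(C)[C@H](CC(=O)OC)C1=C[C@@H]2C(=O)O[C@@H]3C[C@](C)(O)[C@@H]([C@H]23)[C@]12OC(=O)C[C@@H]2OC(=O)c4ccc(cc4)[N+](=O)[O-]
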